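# Pestalone G by photochemical diazo ketone / siloxyacetylene benzannulation of ring B

## Structural features

Pestalone G is a benzophenone: two benzene rings, ring A and ring B, joined only through one ketone carbon. It has no stereocentre, so no stereocentres stand next to each other. Ring A (C1 to C6) is hexasubstituted: ketone at C1, methoxy at C2, chlorine at C3, methyl at C4, bromine at C5 and a free hydroxyl at C6. The two halogens and the two oxygens are pairwise different and must be placed correctly relative to each other. Ring B (C1' to C6') carries the ketone at C1', a formyl group at C2', hydroxyls at C3' and C5', hydrogen at C4' and a prenyl group at C6'. All four positions ortho to the ketone are occupied, so the diaryl ketone is severely crowded and hard to make by joining two finished rings. The fragile groups are: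
- the aldehyde beside the ketone (lactol and phthalide formation);
- the prenyl group beside the C5' hydroxyl (acid closes a chroman);
- the C–Br bond (metal exchange, reduction, short-wave light);
- the electron-rich C4'–H position.

The real difficulty is the crowded ketone together with the Br/Cl versus OH/OMe pattern of ring A. The key step uses the C3'(O)–C4'(H)–C5'(OH) edge of ring B, flanked by carbon substituents at C2', C1' and C6'. This is the pattern that a vinylketene and a siloxyacetylene deliver, with ring A and its ketone already attached to the acyclic chain.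

## Logic of the disconnections

**29 ⇒ 27.** Only the O–CH2 bond of the methoxymethyl ether on the C6 oxygen and the O–Si bonds at C3' and C5' are cut. The phenols must stay masked through hydride reduction and activated-DMSO oxidation. The forward step must free three phenols without acid-closing the prenyl group onto the C5' oxygen, without touching the C2 methyl ether and without disturbing the keto aldehyde. The acetal is therefore cleaved while ring B is still silylated, and fluoride comes last.

**27 ⇒ 26 ⇒ 25.** No skeletal bond is cut. The formyl carbon at C2' is traced back to a methyl ester and the ketone is allowed to pass through the alcohol. An ester is what the ring-forming step can carry, and exhaustive reduction avoids any need to tell a hindered ester from a hindered ketone. The forward oxidation must convert both carbinols of 26 at once, because a mono-aldehyde would close to a lactol and end as a phthalide.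

**25 ⇒ 24.** The O–Si bond at C5' is cut. The ring-forming step leaves this phenol free, and it has an open ortho position (C4') that activated DMSO would attack. The forward step is a simple silylation that also makes both ring B oxygens leave together at the end.

**24 ⇒ 15 + 19.** Four ring B bonds are cut: C1'–C2', C2'–C3', C4'–C5' and C5'–C6'. Ring B falls apart into a two-carbon ynol ether and an acyclic diazo enone that already holds ring A, the ketone, the prenyl group and the formyl carbon as an ester. No bond is then made next to the crowded ketone once the ring exists. The forward step needs alkenyl migration in the Wolff rearrangement, one regiochemistry in the [2+2] step and a productive 6π closure. Two design changes to 15 serve these demands: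
- The chain double bond is E, not Z. The doubly allylic CH2 then lies away from the diazo carbon and from the ketene, and H rather than CH2 points inward in the ring closure.
- Near-UV light is used, to spare the C–Br bond.

**15 ⇒ 12 + 14 (and 14 ⇒ 13).** The C1'=C6' double bond (C4=C5 of the chain) is cut by a Knoevenagel disconnection. This places the prenyl group as a simple aldehyde and leaves a 1,3-diketone with one acidic CH2. The forward step must not move the β,γ-double bond of 14, or the skipped diene of 15, into conjugation. It should give the E isomer.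

**12 ⇒ 11 ⇒ 7 + 9 (and 9 ⇒ 8).** The bond between the future benzophenone carbonyl carbon and C1' is cut. It is made as an aldol addition of an unhindered methyl ketone enolate to the ring A aldehyde, then oxidised. This replaces acylation with a hindered aroyl chloride, avoids O-acylation, and saves the ester hydrolysis and acid chloride steps. The forward step needs γ-deprotonation of 9 without loss of the diazo group, and an oxidation that stops at the diketone.

**19 ⇒ 16.** The O–Si and C–O bonds of the ynol ether are cut back to acetylene, by oxidation of the acetylide to the ynolate and O-silylation. The bulky silyl group must go to oxygen, not carbon.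

**7 ⇒ 6 ⇒ 5 ⇒ 4 ⇒ 3 ⇒ 1.** The O–CH2 (acetal), C5–Br, C3–Cl and C1–CHO bonds are cut in turn, and one O–CH3 bond is formed in the retrosynthetic sense. The symmetric compound 3 makes the mono-demethylation unambiguous. The free phenol of 4 then directs chlorine para to itself, which leaves only the position beside the hydroxyl for bromine. The forward sequence needs clean para selectivity in the first halogenation.

## Other disconnections considered

**Alternative 1: ring A closed last by a Claisen-type cyclisation.**
- Cut: the ring A bond between the carbon that later carries bromine and the hydroxyl-bearing carbon. In the ring A numbering used here this is C5–C6; calling it C4–C5 does not fit this numbering, because C4 keeps its methyl group.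
- Forward key step: excess LiN(i-Pr)2 deprotonates a γ-methyl group of the chloro enone A1, methyl 4-chloro-2-[2-(dimethoxymethyl)-3,5-bis(methoxymethoxy)-6-(3-methylbut-2-en-1-yl)benzoyl]-5-methyl-3-oxohex-4-enoate. The carbanion attacks the ester carbon and the ring tautomerises to the chlororesorcinol A2, (3-chloro-2,6-dihydroxy-4-methylphenyl)[2-(dimethoxymethyl)-3,5-bis(methoxymethoxy)-6-(3-methylbut-2-en-1-yl)phenyl]methanone.
- In its favour: the chlorine position is fixed by the acyclic precursor, which is better than the electrophilic chlorination of the chosen plan. The chemistry is anionic, with no diazo compound and no light.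
- Against it here: A2 has two chelated hydroxyls, and only the one beside chlorine may be methylated. C5 must then be brominated in the presence of the electron-rich ring B with its free C4' position. A1 itself needs C-acylation of a β-keto ester with a doubly ortho-substituted aroyl unit.
- Comparison: on structure, this plan does not simplify ring B at all; the full hexasubstituted ring B must be made separately. The chosen plan builds ring B in one step and builds ring A by simple substitution. On mechanism, the alternative is more conservative. On step economy it is expected to be longer, because of the separate ring B synthesis and three late ring A operations.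

**Alternative 2: ring B as a cyclohexanedione by Michael–Claisen, aromatised late.**
- Cut: C1'–C2' and C3'–C4'.
- Forward key step: under NaOMe, dimethyl malonate adds to C1' of the enedione A3, 1-Ar-3-(3-methylbut-2-en-1-yl)pent-2-ene-1,4-dione. The methyl ketone enolate then closes onto a malonate ester to give A4, methyl 2-(ArCO)-3-(3-methylbut-2-en-1-yl)-4,6-dioxocyclohexane-1-carboxylate.
- In its favour: Michael addition followed by Claisen closure to a cyclohexane-1,3-dione is textbook chemistry with cheap reagents. On precedent for the bond-forming event it is better than the chosen plan. Like the chosen plan, it has ring A and the ketone in place before ring B exists, so the two are equal on that point.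
- Against it here: A3 is an unsymmetrical enedione, so the malonate could add at either alkene carbon. A4 is two hydrogens short of aromatic, and the usual ways to aromatise such diones (halogenation and elimination, quinone or iodine oxidation) endanger the prenyl double bond. A3 is itself not a short target.
- Comparison: the chosen plan gives ring B directly at the aromatic oxidation level with the two oxygens differentiated. The alternative needs an extra oxidation and is expected to be about equal in length or slightly longer. It is mechanistically safer in the ring-forming step and riskier in the aromatisation.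

**Alternative 3: ring B by Diels–Alder reaction on a ring A alkynoate.**
- Cut: C1'–C6' and C2'–C3'.
- Forward key step: the alkynoate A5, methyl 4-Ar-4-(tert-butyldimethylsilyloxy)but-2-ynoate, and the diene A6, 1-methoxy-7-methyl-1,3-bis(trimethylsilyloxy)octa-1,3,6-triene, combine in a thermal [4+2] cycloaddition. Loss of methanol and the silyl groups gives A7, methyl 2-[Ar(tert-butyldimethylsilyloxy)methyl]-4,6-dihydroxy-3-(3-methylbut-2-en-1-yl)benzoate.
- In its favour: both partners are about two steps from 7 and 8. The regiochemistry is electronically matched (nucleophilic diene terminus to the β-carbon of the ynoate). No diazo compound and no light are needed, which is better for the C–Br bond. The ring arrives aromatic, which is equal to the chosen plan.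
- Against it here: the alkyne is activated by one ester only and is shielded by the bulky carbinol carbon, while the diene carries a substituent at its reacting terminus. The temperature needed may exceed what the bis-silyloxy diene tolerates. The γ-oxygenated ynoate is base-sensitive. The ketone still has to be made by oxidation of a very hindered benzhydrol. This last point is no worse than the chosen plan, which also passes through the benzhydrol.
- Comparison: on step economy it is equal or slightly shorter. On mechanism it is more conservative. On structure it gives two undifferentiated phenols, which is equal in effect because both are free in the target. The chosen plan is preferred because it makes the C1' to ketone bond on an unhindered sp3 carbon and closes the ring under very mild conditions. This alternative is kept as the fallback for step 12.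

Key step: step 12

**Remarks on the chemistry (assumptions).**
- Ar stands throughout for 3-bromo-5-chloro-6-methoxy-2-(methoxymethoxy)-4-methylphenyl.
- The diazo enone 15 is taken as the E isomer (homoallylic CH2 trans to the diazo keto carbonyl). The Knoevenagel step is assumed to favour it, because the twisted aroyl group is expected to sit better beside the alkyl chain than the planar diazo keto ester. Any Z isomer would be separated or equilibrated.
- Acetylene gas, anhydrous tert-butyl hydroperoxide, methyl propiolate and prenyl bromide are taken as commercial.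

## Route

**Step 1**
Reactants: 1 3,5-dimethoxytoluene
Product: 3 2,6-dimethoxy-4-methylbenzaldehyde, via aryllithium 2 (not isolated)
Conditions: n-BuLi, TMEDA, THF, 0 °C → rt; DMF, −78 °C → rt; aq. NH4Cl
Reagents that add atoms: N,N-dimethylformamide, CN(C)C=O
Why: Directed ortho-metalation; the position between the two methoxy groups is the most acidic and doubly coordinated, and the aryllithium is formylated by DMF.

**Step 2**
Reactants: 3 2,6-dimethoxy-4-methylbenzaldehyde
Product: 4 2-hydroxy-6-methoxy-4-methylbenzaldehyde
Conditions: BCl3 (1.1 equiv), CH2Cl2, −78 → 0 °C; H2O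
Reagents that add atoms: none
Why: Chelation-assisted ether cleavage ortho to the carbonyl; the two methoxy groups are equivalent and the boron chelate formed after the first cleavage should protect the second.

**Step 3**
Reactants: 4 2-hydroxy-6-methoxy-4-methylbenzaldehyde
Product: 5 3-chloro-6-hydroxy-2-methoxy-4-methylbenzaldehyde
Conditions: SO2Cl2 (1.0 equiv), CH2Cl2/Et2O, 0 °C
Reagents that add atoms: sulfuryl chloride, ClS(Cl)(=O)=O
Why: Electrophilic aromatic chlorination; the free phenol is the stronger para director, so the position para to OH and ortho to OMe should react first, and one equivalent at 0 °C limits dichlorination.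

**Step 4**
Reactants: 5 3-chloro-6-hydroxy-2-methoxy-4-methylbenzaldehyde
Product: 6 3-bromo-5-chloro-2-hydroxy-6-methoxy-4-methylbenzaldehyde
Conditions: NBS, MeCN, 0 °C → rt, dark
Reagents that add atoms: N-bromosuccinimide, BrN1C(=O)CCC1=O
Why: Electrophilic aromatic bromination at the only free ring position, which is ortho to the phenol; exclusion of light avoids benzylic bromination.

**Step 5**
Reactants: 6 3-bromo-5-chloro-2-hydroxy-6-methoxy-4-methylbenzaldehyde
Product: 7 3-bromo-5-chloro-6-methoxy-2-(methoxymethoxy)-4-methylbenzaldehyde (ArCHO)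
Conditions: MOMCl, i-Pr2NEt, CH2Cl2, 0 °C → 40 °C
Reagents that add atoms: chloromethyl methyl ether, COCCl
Why: O-alkylation of the phenol to a methoxymethyl acetal; this group cannot migrate to a neighbouring alkoxide in steps 7 and 14, as a silyl ether could.

**Step 6**
Reactants: 8 methyl acetoacetate
Product: 9 methyl 2-diazo-3-oxobutanoate
Conditions: 4-acetamidobenzenesulfonyl azide, Et3N, MeCN, 0 °C → rt
Reagents that add atoms: 4-acetamidobenzenesulfonyl azide, CC(=O)Nc1ccc(cc1)S(=O)(=O)N=[N+]=[N-]
Why: Regitz diazo transfer to the active methylene of a β-keto ester.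

**Step 7**
Reactants: 9 methyl 2-diazo-3-oxobutanoate; 7 ArCHO
Product: 11 methyl 5-Ar-2-diazo-5-hydroxy-3-oxopentanoate (racemic), via lithium enolate 10 (not isolated)
Conditions: LiN(SiMe3)2, THF, −78 °C; then 7, −78 °C; aq. NH4Cl at −78 °C
Reagents that add atoms: none
Why: Aldol addition; the diazo carbon has no hydrogen, so the amide base deprotonates only the methyl group, and the small enolate adds to the hindered aldehyde with a cold quench to prevent retro-aldol. The new carbinol centre is formed racemic and is removed in step 8.

**Step 8**
Reactants: 11 methyl 5-Ar-2-diazo-5-hydroxy-3-oxopentanoate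
Product: 12 methyl 5-Ar-2-diazo-3,5-dioxopentanoate
Conditions: Dess–Martin periodinane (1.1 equiv), NaHCO3, CH2Cl2, 0 °C
Reagents that add atoms: none
Why: Dess–Martin oxidation of a β-hydroxy ketone to the 1,3-diketone under buffered, neutral conditions that leave the diazo group intact; limiting the oxidant avoids over-oxidation at the central carbon, and the product is used promptly.

**Step 9**
Reactants: 13 4-methylpent-3-en-1-ol
Product: 14 4-methylpent-3-enal
Conditions: Dess–Martin periodinane, NaHCO3, CH2Cl2, 0 °C; solution used directly
Reagents that add atoms: none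
Why: Buffered Dess–Martin oxidation of a homoallylic alcohol; the absence of base should keep the double bond out of conjugation.

**Step 10**
Reactants: 12 methyl 5-Ar-2-diazo-3,5-dioxopentanoate; 14 4-methylpent-3-enal
Product: 15 methyl (4E)-4-(ArCO)-2-diazo-8-methyl-3-oxonona-4,7-dienoate
Conditions: piperidine (cat.), AcOH (cat.), 4 Å MS, CH2Cl2, 0 °C
Reagents that add atoms: none
Why: Knoevenagel condensation of the acidic diketone CH2 with the aldehyde; low temperature and an acid-rich buffer should limit migration of either double bond into conjugation. The E isomer is expected to be favoured for the reason given in the remarks.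

**Step 11**
Reactants: 16 acetylene
Product: 19 (triisopropylsilyloxy)ethyne, via lithium acetylide 17 (not isolated), via lithium ethynolate 18 (not isolated)
Conditions: n-BuLi, THF, −78 °C; t-BuOOLi (from t-BuOOH and LiN(SiMe3)2), −78 → 0 °C; i-Pr3SiOTf, −78 °C
Reagents that add atoms: tert-butyl hydroperoxide, CC(C)(C)OO; triisopropylsilyl trifluoromethanesulfonate, CC(C)[Si](OS(=O)(=O)C(F)(F)F)(C(C)C)C(C)C
Why: Electrophilic oxidation of a lithium acetylide by a lithium alkyl peroxide gives the ynolate, and the bulky silyl triflate silylates it on oxygen.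

**Step 12 (key step)**
Reactants: 15 methyl (4E)-4-(ArCO)-2-diazo-8-methyl-3-oxonona-4,7-dienoate; 19 (triisopropylsilyloxy)ethyne
Product: 24 methyl 2-(ArCO)-4-hydroxy-3-(3-methylbut-2-en-1-yl)-6-(triisopropylsilyloxy)benzoate, via vinylketene 20 (not isolated), via vinylcyclobutenone 21 (not isolated), via dienylketene 22 (not isolated), via cyclohexadienone 23 (not isolated)
Conditions: 19 (3 equiv), hν (365 nm), ClCH2CH2Cl, 20 °C; then 80 °C
Reagents that add atoms: none
Why: Proposed new method: irradiation expels N2 from 15 and the alkenyl carbon C1' migrates from the ketone carbon to the diazo carbon (Wolff rearrangement, C1'–C2') to give the ester-substituted vinylketene 20, whose ketene carbon C5' is attacked by the electron-rich CH terminus of 19 while the silyloxy carbon bonds to C2', closing the four-membered ring of 21 by [2+2] cycloaddition (C4'–C5' and C2'–C3'). Warming opens 21 by conrotatory 4π electrocyclic cleavage of the C2'–C5' bond to the dienylketene 22, which closes the six-membered ring B by disrotatory 6π electrocyclisation (C5'–C6') to 23 and tautomerises to the phenol 24. The closest known reaction type is the Danheiser benzannulation of α-diazo enones with siloxyacetylenes through a photochemical Wolff rearrangement; a vinylketene carrying both an ester on the ketene carbon and an acyl group on the vinyl unit lies outside it. Alkenyl rather than methoxy migration is expected because alkoxy groups migrate poorly in Wolff rearrangements of 2-diazo-3-oxo esters. The [2+2] regiochemistry follows from the polarisation of the partners (nucleophilic CH of the ynol ether, ketene carbon made more electrophilic by the ester) and alone puts OSi at C3' and H at C4'. The 4π opening is reversible and only the isomer with the alkenyl group turned toward the ketene is drained by 6π closure and aromatisation, so an opening with the ester turned inward should revert and be corrected. The E geometry of 15 keeps the doubly allylic CH2 away from the ketene (no 1,5-hydrogen shift) and puts H, not CH2, inside the 6π transition state. No stereocentre survives, since C2' of 21 and C6' of 23 both become sp2 carbons; 365 nm light is chosen to excite the diazo chromophore while sparing the C–Br bond.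

**Step 13**
Reactants: 24 methyl 2-(ArCO)-4-hydroxy-3-(3-methylbut-2-en-1-yl)-6-(triisopropylsilyloxy)benzoate
Product: 25 methyl 2-(ArCO)-3-(3-methylbut-2-en-1-yl)-4,6-bis(triisopropylsilyloxy)benzoate
Conditions: i-Pr3SiOTf, 2,6-lutidine, CH2Cl2, 0 °C
Reagents that add atoms: triisopropylsilyl trifluoromethanesulfonate, CC(C)[Si](OS(=O)(=O)C(F)(F)F)(C(C)C)C(C)C
Why: O-silylation of the free C5' phenol; it shields the open C4' position from activated DMSO in step 15 and keeps the phenol from adding to the prenyl group in step 16.

**Step 14**
Reactants: 25 methyl 2-(ArCO)-3-(3-methylbut-2-en-1-yl)-4,6-bis(triisopropylsilyloxy)benzoate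
Product: 26 Ar[2-(hydroxymethyl)-6-(3-methylbut-2-en-1-yl)-3,5-bis(triisopropylsilyloxy)phenyl]methanol (racemic)
Conditions: LiAlH4 (excess), THF, 0 °C → rt; aq. NaOH
Reagents that add atoms: none
Why: Exhaustive hydride reduction of ester and diaryl ketone; whichever carbonyl reacts first, a transient phthalide is also reduced, so one diol results. The benzhydrol centre is formed racemic and is removed in step 15.

**Step 15**
Reactants: 26 Ar[2-(hydroxymethyl)-6-(3-methylbut-2-en-1-yl)-3,5-bis(triisopropylsilyloxy)phenyl]methanol
Product: 27 2-(ArCO)-3-(3-methylbut-2-en-1-yl)-4,6-bis(triisopropylsilyloxy)benzaldehyde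
Conditions: (COCl)2, DMSO, CH2Cl2, −78 → −45 °C; Et3N, −78 → 0 °C
Reagents that add atoms: none
Why: Double Swern oxidation; both hydroxyls are converted to alkoxysulfonium ions before any base is added, so no hydroxy aldehyde is present to close to a lactol, and both carbonyls appear together when Et3N is added.

**Step 16**
Reactants: 27 2-(ArCO)-3-(3-methylbut-2-en-1-yl)-4,6-bis(triisopropylsilyloxy)benzaldehyde
Product: 29 Pestalone G, 2-(3-bromo-5-chloro-2-hydroxy-6-methoxy-4-methylbenzoyl)-4,6-dihydroxy-3-(3-methylbut-2-en-1-yl)benzaldehyde, via ring A trimethylsilyl ether 28 (not isolated)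
Conditions: Me3SiBr, 4 Å MS, CH2Cl2, −30 °C; then Bu4NF, AcOH, THF, 0 °C
Reagents that add atoms: none
Why: Silyl bromide cleavage of the acetal while both ring B phenols are still silylated, so no free phenol sits beside the prenyl group under Lewis-acidic conditions; buffered fluoride then removes the three silyl groups without exposing the keto aldehyde to base.

## Compound list

Ar = 3-bromo-5-chloro-6-methoxy-2-(methoxymethoxy)-4-methylphenyl.

1 | 3,5-dimethoxytoluene | COc1cc(C)cc(OC)c1 | starting material
2 | (2,6-dimethoxy-4-methylphenyl)lithium | [Li]c1c(OC)cc(C)cc1OC | intermediate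
3 | 2,6-dimethoxy-4-methylbenzaldehyde | COc1cc(C)cc(OC)c1C=O | intermediate
4 | 2-hydroxy-6-methoxy-4-methylbenzaldehyde | COc1cc(C)cc(O)c1C=O | intermediate
5 | 3-chloro-6-hydroxy-2-methoxy-4-methylbenzaldehyde | COc1c(Cl)c(C)cc(O)c1C=O | intermediate
6 | 3-bromo-5-chloro-2-hydroxy-6-methoxy-4-methylbenzaldehyde | COc1c(Cl)c(C)c(Br)c(O)c1C=O | intermediate
7 | 3-bromo-5-chloro-6-methoxy-2-(methoxymethoxy)-4-methylbenzaldehyde (ArCHO) | COCOc1c(Br)c(C)c(Cl)c(OC)c1C=O | intermediate
8 | methyl acetoacetate | COC(=O)CC(C)=O | starting material
9 | methyl 2-diazo-3-oxobutanoate | COC(=O)C(=[N+]=[N-])C(C)=O | intermediate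
10 | lithium 3-diazo-4-methoxy-4-oxobut-1-en-2-olate | [Li]OC(=C)C(=[N+]=[N-])C(=O)OC | intermediate
11 | methyl 5-Ar-2-diazo-5-hydroxy-3-oxopentanoate (racemic) | COC(=O)C(=[N+]=[N-])C(=O)CC(O)c1c(OC)c(Cl)c(C)c(Br)c1OCOC | intermediate
12 | methyl 5-Ar-2-diazo-3,5-dioxopentanoate | COC(=O)C(=[N+]=[N-])C(=O)CC(=O)c1c(OC)c(Cl)c(C)c(Br)c1OCOC | intermediate
13 | 4-methylpent-3-en-1-ol | CC(C)=CCCO | starting material
14 | 4-methylpent-3-enal | CC(C)=CCC=O | intermediate
15 | methyl (4E)-4-(ArCO)-2-diazo-8-methyl-3-oxonona-4,7-dienoate | COC(=O)C(=[N+]=[N-])C(=O)/C(=C/CC=C(C)C)C(=O)c1c(OC)c(Cl)c(C)c(Br)c1OCOC | intermediate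
16 | acetylene | C#C | starting material
17 | lithium acetylide | [Li]C#C | intermediate
18 | lithium ethynolate | [Li]OC#C | intermediate
19 | (triisopropylsilyloxy)ethyne | C#CO[Si](C(C)C)(C(C)C)C(C)C | intermediate
20 | methyl (3Z)-3-(ArCO)-7-methyl-2-(oxomethylidene)octa-3,6-dienoate | O=C=C(C(=O)OC)/C(=C/CC=C(C)C)C(=O)c1c(OC)c(Cl)c(C)c(Br)c1OCOC | intermediate
21 | methyl 1-[(2Z)-1-Ar-6-methyl-1-oxohepta-2,5-dien-2-yl]-4-oxo-2-(triisopropylsilyloxy)cyclobut-2-ene-1-carboxylate (racemic) | O=C1C=C(O[Si](C(C)C)(C(C)C)C(C)C)C1(C(=O)OC)/C(=C/CC=C(C)C)C(=O)c1c(OC)c(Cl)c(C)c(Br)c1OCOC | intermediate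
22 | methyl (2Z)-2-[(2Z)-1-Ar-6-methyl-1-oxohepta-2,5-dien-2-yl]-5-oxo-3-(triisopropylsilyloxy)penta-2,4-dienoate | O=C=C/C(O[Si](C(C)C)(C(C)C)C(C)C)=C(C(=O)OC)\C(C(=O)c1c(OC)c(Cl)c(C)c(Br)c1OCOC)=C\CC=C(C)C | intermediate
23 | methyl 2-(ArCO)-3-(3-methylbut-2-en-1-yl)-4-oxo-6-(triisopropylsilyloxy)cyclohexa-1,5-diene-1-carboxylate (racemic) | O=C1C=C(O[Si](C(C)C)(C(C)C)C(C)C)C(C(=O)OC)=C(C(=O)c2c(OC)c(Cl)c(C)c(Br)c2OCOC)C1CC=C(C)C | intermediate
24 | methyl 2-(ArCO)-4-hydroxy-3-(3-methylbut-2-en-1-yl)-6-(triisopropylsilyloxy)benzoate | COC(=O)c1c(O[Si](C(C)C)(C(C)C)C(C)C)cc(O)c(CC=C(C)C)c1C(=O)c1c(OC)c(Cl)c(C)c(Br)c1OCOC | intermediate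
25 | methyl 2-(ArCO)-3-(3-methylbut-2-en-1-yl)-4,6-bis(triisopropylsilyloxy)benzoate | COC(=O)c1c(O[Si](C(C)C)(C(C)C)C(C)C)cc(O[Si](C(C)C)(C(C)C)C(C)C)c(CC=C(C)C)c1C(=O)c1c(OC)c(Cl)c(C)c(Br)c1OCOC | intermediate
26 | Ar[2-(hydroxymethyl)-6-(3-methylbut-2-en-1-yl)-3,5-bis(triisopropylsilyloxy)phenyl]methanol (racemic) | OCc1c(O[Si](C(C)C)(C(C)C)C(C)C)cc(O[Si](C(C)C)(C(C)C)C(C)C)c(CC=C(C)C)c1C(O)c1c(OC)c(Cl)c(C)c(Br)c1OCOC | intermediate
27 | 2-(ArCO)-3-(3-methylbut-2-en-1-yl)-4,6-bis(triisopropylsilyloxy)benzaldehyde | O=Cc1c(O[Si](C(C)C)(C(C)C)C(C)C)cc(O[Si](C(C)C)(C(C)C)C(C)C)c(CC=C(C)C)c1C(=O)c1c(OC)c(Cl)c(C)c(Br)c1OCOC | intermediate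
28 | 2-[3-bromo-5-chloro-6-methoxy-4-methyl-2-(trimethylsilyloxy)benzoyl]-3-(3-methylbut-2-en-1-yl)-4,6-bis(triisopropylsilyloxy)benzaldehyde | O=Cc1c(O[Si](C(C)C)(C(C)C)C(C)C)cc(O[Si](C(C)C)(C(C)C)C(C)C)c(CC=C(C)C)c1C(=O)c1c(OC)c(Cl)c(C)c(Br)c1O[Si](C)(C)C | intermediate
29 | Pestalone G, 2-(3-bromo-5-chloro-2-hydroxy-6-methoxy-4-methylbenzoyl)-4,6-dihydroxy-3-(3-methylbut-2-en-1-yl)benzaldehyde | COc1c(Cl)c(C)c(Br)c(O)c1C(=O)c1c(C=O)c(O)cc(O)c1CC=C(C)C | target

## Step count and least certain steps

Total: 16 steps. Longest linear sequence: 13 steps (steps 1–5, 7, 8, 10, 12–16, from 1).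

**Step 12 (key step, proposed new method).**
- What may go wrong:
  - The ester-bearing ketene is also an oxa-diene and could add the ynol ether in a [4+2] mode instead of [2+2].
  - Irradiation could isomerise the enone to the Z form, which opens a 1,5-hydrogen shift in the ketene.
  - Ring opening with the ester inward could divert material through closure on the ester oxygen.
  - The aryl ketone chromophore could abstract hydrogen from its ortho alkoxy groups, or the C–Br bond could cleave.
- Fallback (known chemistry; the Diels–Alder route of alternative 3, adapted so that it rejoins the route). It sets out from 7 and 8 and comes back at 26.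
  - Aldehyde 7 would be treated with lithiated methyl propiolate (LiN(SiMe3)2, THF, −78 °C) and the alkoxide acetylated in the same flask with Ac2O, to give methyl 4-acetoxy-4-Ar-but-2-ynoate F1.
  - The dianion of 8 (NaH, then n-BuLi) would be alkylated with prenyl bromide to methyl 7-methyl-3-oxooct-6-enoate F2.
  - Two silylations (Me3SiCl/Et3N, then LiN(i-Pr)2/Me3SiCl) would convert F2 into 1-methoxy-7-methyl-1,3-bis(trimethylsilyloxy)octa-1,3,6-triene F3, the same compound as A6.
  - Diels–Alder reaction of F1 with F3 in toluene at 80–110 °C, followed by mild acidic work-up, should give methyl 2-[acetoxy(Ar)methyl]-4,6-dihydroxy-3-(3-methylbut-2-en-1-yl)benzoate F4.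
  - Silylation of both phenols (i-Pr3SiOTf, 2,6-lutidine) would give methyl 2-[acetoxy(Ar)methyl]-3-(3-methylbut-2-en-1-yl)-4,6-bis(triisopropylsilyloxy)benzoate F5.
  - LiAlH4 would reduce both esters of F5 to the diol 26.

**Step 10 (Knoevenagel condensation).**
- What may go wrong: amine-induced migration of the β,γ-double bond of 14, or of the skipped diene in 15, into conjugation; a second Michael addition of 12 to the product; an unfavourable E/Z ratio.
- Fallback (alkylation then selenoxide elimination). It sets out from 12 and 13 and comes back at 15.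
  - Alcohol 13 would be converted (I2, PPh3, imidazole) into 5-iodo-2-methylpent-2-ene F6.
  - C-alkylation of 12 with F6 (K2CO3, acetone) would give methyl 5-Ar-2-diazo-4-(4-methylpent-3-en-1-yl)-3,5-dioxopentanoate F7.
  - Selenenylation of its sodium enolate (NaH, THF; PhSeBr, −78 °C) would give methyl 5-Ar-2-diazo-4-(4-methylpent-3-en-1-yl)-3,5-dioxo-4-(phenylselanyl)pentanoate F8.
  - Oxidation (H2O2, pyridine, CH2Cl2, 0 °C) and syn-elimination of the selenoxide, which has β-hydrogens only on the side-chain CH2, would give 15 under neutral conditions.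

**Step 3 (first halogenation).**
- What may go wrong: incomplete para selectivity, with chlorine partly entering beside the hydroxyl, and over-chlorination. The error would carry through as the Br/Cl-exchanged isomer.
- Fallback (halogenate before differentiating the oxygens). It sets out from 3 and comes back at 6.
  - Monobromination of the symmetric 3 (NBS, MeCN) can give only 3-bromo-2,6-dimethoxy-4-methylbenzaldehyde F9.
  - BCl3 should then cleave the more congested methoxy group, the one flanked by bromine and the formyl group, to give 3-bromo-2-hydroxy-6-methoxy-4-methylbenzaldehyde F10.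
  - Chlorination (SO2Cl2) at the single remaining ring position gives 6.

**Step 15 (double Swern oxidation).**
- What may go wrong: slow activation of the very hindered benzhydrol, so that the primary alcohol is oxidised alone, closes to a lactol and ends as a phthalide; or ionisation of the benzhydrol to a cyclic ether.
- Fallback (oxidise the two carbinols one after the other). It sets out from 26 and comes back at 27.
  - Selective silylation of the primary hydroxyl (Et3SiCl, imidazole, CH2Cl2, 0 °C) would give Ar[6-(3-methylbut-2-en-1-yl)-2-(triethylsilyloxymethyl)-3,5-bis(triisopropylsilyloxy)phenyl]methanol F11.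
  - Dess–Martin oxidation would give Ar[6-(3-methylbut-2-en-1-yl)-2-(triethylsilyloxymethyl)-3,5-bis(triisopropylsilyloxy)phenyl]methanone F12.
  - Mild acid (AcOH, THF, H2O) would remove the triethylsilyl group to give Ar[2-(hydroxymethyl)-6-(3-methylbut-2-en-1-yl)-3,5-bis(triisopropylsilyloxy)phenyl]methanone F13.
  - A second Dess–Martin oxidation would give 27.

## Further compounds

F1 | step 12 | methyl 4-acetoxy-4-Ar-but-2-ynoate (racemic) | COC(=O)C#CC(OC(C)=O)c1c(OC)c(Cl)c(C)c(Br)c1OCOC
F2 | step 12 | methyl 7-methyl-3-oxooct-6-enoate | COC(=O)CC(=O)CCC=C(C)C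
F3 | step 12 | 1-methoxy-7-methyl-1,3-bis(trimethylsilyloxy)octa-1,3,6-triene | COC(O[Si](C)(C)C)=CC(O[Si](C)(C)C)=CCC=C(C)C
F4 | step 12 | methyl 2-[acetoxy(Ar)methyl]-4,6-dihydroxy-3-(3-methylbut-2-en-1-yl)benzoate (racemic) | COC(=O)c1c(O)cc(O)c(CC=C(C)C)c1C(OC(C)=O)c1c(OC)c(Cl)c(C)c(Br)c1OCOC
F5 | step 12 | methyl 2-[acetoxy(Ar)methyl]-3-(3-methylbut-2-en-1-yl)-4,6-bis(triisopropylsilyloxy)benzoate (racemic) | COC(=O)c1c(O[Si](C(C)C)(C(C)C)C(C)C)cc(O[Si](C(C)C)(C(C)C)C(C)C)c(CC=C(C)C)c1C(OC(C)=O)c1c(OC)c(Cl)c(C)c(Br)c1OCOC
F6 | step 10 | 5-iodo-2-methylpent-2-ene | CC(C)=CCCI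
F7 | step 10 | methyl 5-Ar-2-diazo-4-(4-methylpent-3-en-1-yl)-3,5-dioxopentanoate (racemic) | COC(=O)C(=[N+]=[N-])C(=O)C(CCC=C(C)C)C(=O)c1c(OC)c(Cl)c(C)c(Br)c1OCOC
F8 | step 10 | methyl 5-Ar-2-diazo-4-(4-methylpent-3-en-1-yl)-3,5-dioxo-4-(phenylselanyl)pentanoate (racemic) | COC(=O)C(=[N+]=[N-])C(=O)C(CCC=C(C)C)([Se]c1ccccc1)C(=O)c1c(OC)c(Cl)c(C)c(Br)c1OCOC
F9 | step 3 | 3-bromo-2,6-dimethoxy-4-methylbenzaldehyde | COc1cc(C)c(Br)c(OC)c1C=O
F10 | step 3 | 3-bromo-2-hydroxy-6-methoxy-4-methylbenzaldehyde | COc1cc(C)c(Br)c(O)c1C=O
F11 | step 15 | Ar[6-(3-methylbut-2-en-1-yl)-2-(triethylsilyloxymethyl)-3,5-bis(triisopropylsilyloxy)phenyl]methanol (racemic) | CC[Si](CC)(CC)OCc1c(O[Si](C(C)C)(C(C)C)C(C)C)cc(O[Si](C(C)C)(C(C)C)C(C)C)c(CC=C(C)C)c1C(O)c1c(OC)c(Cl)c(C)c(Br)c1OCOC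
F12 | step 15 | Ar[6-(3-methylbut-2-en-1-yl)-2-(triethylsilyloxymethyl)-3,5-bis(triisopropylsilyloxy)phenyl]methanone | CC[Si](CC)(CC)OCc1c(O[Si](C(C)C)(C(C)C)C(C)C)cc(O[Si](C(C)C)(C(C)C)C(C)C)c(CC=C(C)C)c1C(=O)c1c(OC)c(Cl)c(C)c(Br)c1OCOC
F13 | step 15 | Ar[2-(hydroxymethyl)-6-(3-methylbut-2-en-1-yl)-3,5-bis(triisopropylsilyloxy)phenyl]methanone | OCc1c(O[Si](C(C)C)(C(C)C)C(C)C)cc(O[Si](C(C)C)(C(C)C)C(C)C)c(CC=C(C)C)c1C(=O)c1c(OC)c(Cl)c(C)c(Br)c1OCOC
A1 | alternative 1 | methyl 4-chloro-2-[2-(dimethoxymethyl)-3,5-bis(methoxymethoxy)-6-(3-methylbut-2-en-1-yl)benzoyl]-5-methyl-3-oxohex-4-enoate | COC(=O)C(C(=O)C(Cl)=C(C)C)C(=O)c1c(C(OC)OC)c(OCOC)cc(OCOC)c1CC=C(C)C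
A2 | alternative 1 | (3-chloro-2,6-dihydroxy-4-methylphenyl)[2-(dimethoxymethyl)-3,5-bis(methoxymethoxy)-6-(3-methylbut-2-en-1-yl)phenyl]methanone | Cc1cc(O)c(C(=O)c2c(C(OC)OC)c(OCOC)cc(OCOC)c2CC=C(C)C)c(O)c1Cl
A3 | alternative 2 | 1-Ar-3-(3-methylbut-2-en-1-yl)pent-2-ene-1,4-dione | CC(=O)C(CC=C(C)C)=CC(=O)c1c(OC)c(Cl)c(C)c(Br)c1OCOC
A4 | alternative 2 | methyl 2-(ArCO)-3-(3-methylbut-2-en-1-yl)-4,6-dioxocyclohexane-1-carboxylate (diastereomer mixture) | COC(=O)C1C(=O)CC(=O)C(CC=C(C)C)C1C(=O)c1c(OC)c(Cl)c(C)c(Br)c1OCOC
A5 | alternative 3 | methyl 4-Ar-4-(tert-butyldimethylsilyloxy)but-2-ynoate (racemic) | COC(=O)C#CC(O[Si](C)(C)C(C)(C)C)c1c(OC)c(Cl)c(C)c(Br)c1OCOC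
A6 | alternative 3 | 1-methoxy-7-methyl-1,3-bis(trimethylsilyloxy)octa-1,3,6-triene | COC(O[Si](C)(C)C)=CC(O[Si](C)(C)C)=CCC=C(C)C
A7 | alternative 3 | methyl 2-[Ar(tert-butyldimethylsilyloxy)methyl]-4,6-dihydroxy-3-(3-methylbut-2-en-1-yl)benzoate (racemic) | COC(=O)c1c(O)cc(O)c(CC=C(C)C)c1C(O[Si](C)(C)C(C)(C)C)c1c(OC)c(Cl)c(C)c(Br)c1OCOC
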